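(All runs were computed with made-up constants, and the scatter is random.)

In the ochre run at 40.0 min, the product and starting material readings leave a remainder of 14.7% of the charge, which on 0.44 M is 0.0647 M. In the teal run the remainder grows from 8.40% at 10.0 min to 10.0% at 40.0 min, and on 0.65 M that too reads 0.0650 M. Both flasks were charged with 0.065 M of protic impurity. So I read the remainder as the impurity taking its own molar amount of starting material early on, and I reckon with what it leaves free.

| flask | starting material | reagent | protic impurity | catalyst | temperature | remark | time |
|---|---|---|---|---|---|---|---|
| teal | 0.65 M | 0.16 M | 0.065 M | 2 mM | 15 °C | run made earlier |  |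
| grey | 0.65 M | 0.33 M | 0.065 M | 2 mM | 26 °C | run made earlier |  |
| green | 0.65 M | 0.64 M | 0.065 M | 2 mM | 15 °C | run made earlier |  |
| ochre | 0.44 M | 0.65 M | 0.065 M | 2 mM | 26 °C | run made earlier |  |
| west | 1.2 M | 0.150 M | 0.0650 M | 3.0 mM | 20 °C |  | 80 min |
| north-east | 0.65 M | 0.650 M | 0.0650 M | 2.0 mM | 20 °C |  | 80 min |
| east | 0.30 M | 0.200 M | 0.0650 M | 2.0 mM | 20 °C |  | 80 min |
| south-west | 1.0 M | 0.300 M | 0.0650 M | 3.0 mM | 20 °C |  | 80 min |

- teal (time / min: product / %, starting material / %): 10.0: 2.6, 89.0; 20.0: 5.9, 85.2; 30.0: 7.3, 82.6; 40.0: 9.1, 80.9
- grey (time / min: product / %, starting material / %): 5.00: 6.2, 85.0; 15.0: 15.3, 74.7; 25.0: 22.2, 67.4; 40.0: 29.6, 60.0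
- green (time / min: product / %, starting material / %): 3.00: 3.9, 92.5; 8.00: 9.4, 83.4; 15.0: 15.9, 74.7; 40.0: 34.2, 55.8
- ochre (time / min: product / %, starting material / %): 3.00: 8.5, 82.9; 8.00: 19.9, 67.2; 15.0: 31.8, 54.1; 40.0: 56.9, 28.4

(scatter of a reading: 0.3 percentage points)

1. the flasks by amount of product, in percent of the starting material charged, highest first, at 80 min (west / north-east / east / south-west)
2. the amount of product, in percent of the starting material charged of the flask you put first, at 80 min
3. the amount of product, in percent of the starting material charged of the flask you put last, at 80 min

- no earlier run changes the charge of catalyst; that part of a forecast is a guess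

I have to choose which recipe to charge next, and for that I use the ceiling: the smaller of the free starting material (charge minus impurity) and the reagent, as a percentage of the starting material charged. It assumes one reagent per product, which the runs do not test. In west the reagent, 0.150 M, stands below the free 1.14 M, so the ceiling is 12.5%, and south-west gets 30.0% and east 66.7%. In north-east the free 0.585 M falls below the reagent, so starting material is the limiting reagent there, and the ceiling is the highest at 90.0%. I charge north-east, and I add no starting material to west, since that divides the same reagent over a larger charge. A ceiling carries no clock, though, so the forecast supplies the rates. It gives north-east > east > south-west > west, with 58% (54% to 62%) first and 11.9% (11% to 12.5%) last, and it warns: “East versus south-west is nearly a tie”.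

The flasks give north-east > east > south-west > west, with 59.8% first and 11.8% last; east holds 29.2% and south-west 27.3%.

    starting material + protic impurity → quenched substrate (k = 0.420 /M/min, Ea = 63.0 kJ/mol)
    starting material + reagent + catalyst → product + catalyst, rate k2*[starting material]*[reagent]*[catalyst]/(1 + ([starting material]/sat2)) (1.20 M, k = 22.0 /M²/min, Ea = 48.0 kJ/mol)
    (constants at 20 °C)

North-east stands at 59.8% under its ceiling of 90.0% in part because it is read at 80.0 min and not at 800 min, when it holds 88.9%, and in part because of the crowding by starting material in the product step, without which it holds 64.9% at the asked time. West ends at 11.8% under its ceiling of 12.5%, with 5.33% of its reagent left at 80.0 min. The neighbour of west charged with 0.30 M of starting material has a ceiling of 50.0%, and it holds 28.9% of product at 80.0 min with 42% of its reagent still there.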